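## The problem

Gericudranin D (19) is a trans-dihydroflavonol: rings A and C form a 2,3-dihydro-4H-chromen-4-one that carries a 4-hydroxyphenyl group (ring B) at C2 and a hydroxyl at C3, and ring A is a fully substituted phloroglucinol unit with hydroxyls at C5 and C7 and 4-hydroxybenzyl groups at C6 and C8. The only stereocentres are C2 (R) and C3 (R), adjacent and trans. An aryl group already in place at C2 can steer an incoming oxygen to the opposite face at C3, whereas a C3 oxygen is a poor handle for building C2, so C2 should be set first and C3 under its control. The compound does not tolerate base: enolisation towards C3 epimerises that centre, β-elimination of the ring oxygen opens ring C and scrambles C2, and the α-ketol is easily dehydrogenated to the flavonol. Five phenols and two electron-rich diarylmethane CH2 groups exclude hard oxidants, and the benzylic C2–O bond limits reductive conditions. The two identical benzyl groups occupy the only two nucleophilic CH positions of a 5,7-dioxygenated benzopyran, so they can be placed on an achiral precursor in which C6 and C8 are the sole reactive sites. The feature that opens the structure is the pair of adjacent oxygenated carbons in ring C: the C3 hydroxyl and the C4 ketone are what the C3=C4 bond of a 2-aryl-2H-chromene becomes after cis-dioxygenation and oxidation at C4. The C4 alcohol of the intermediate diol is benzylic to the electron-rich ring A and can therefore be told apart from the C3 alcohol.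

## Retrosynthesis

**19 from 18.** The five aryl O–CH2OMe bonds are cut, leading from 19 to penta-O-methoxymethyl ether 18. Acetal protection is preferred to benzyl ethers, whose hydrogenolysis would put the benzylic C2–O bond at risk, and to methyl ethers, which need boron tribromide. The forward step needs only dilute methanolic acid, which trans-dihydroflavonols tolerate.

**18 from 17.** The C4 carbonyl is taken back to a C4 alcohol, giving (2R,3S,4S)-diol 17. The neighbouring option, oxidising a flavan-3-ol at C4 with a quinone, would also attack the two diarylmethane CH2 groups. With the diol, a mild surface oxidant only has to distinguish a doubly alkoxy-activated benzylic alcohol from a saturated secondary one. The C4 stereocentre is erased, so only the C3 outcome of the previous step matters.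

**17 from 15.** The C3–O and C4–O bonds are cut together, giving flav-3-ene 15. Two neighbouring cuts were weighed. Epoxidation of a chalcone followed by ring closure would need an enantioselective epoxidation of a hindered, very electron-rich 2′-hydroxychalcone. α-Hydroxylation of a flavanone enolate invites β-elimination of the ring oxygen. Dihydroxylation avoids both: it is neutral, stereospecifically cis, and lets the existing C2 centre place the C3 oxygen trans to the aryl group. Precursor 15 has one stereocentre and no oxygen on C3 or C4. The forward reaction, OsO4 catalysis through osmate ester 16, must attack only the face opposite the C2 aryl group and must stop at the diol.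

**15 from 11 and 13.** The C2–aryl bond is cut, giving racemic 2-ethoxy-2H-chromene 11 and diethyl arylboronate 13, which meet through benzopyrylium ion 14. The neighbouring route through a flavanone (asymmetric conjugate arylation of a chromone, reduction, dehydration) is longer and passes through a base-labile intermediate. Here the stereocentre is created in the same step that joins ring B, and both partners are achiral. The forward reaction must transfer the aryl group to C2 and not C4 of the pyrylium ion, with control of the face by a chiral diol on boron.

**11 from 10 from 9.** The C2–OEt bond and then the C2–H bond are cut, returning through lactol 10 to coumarin 9. A coumarin is a stable, achiral carrier of the complete ring A/ring C carbon skeleton. Partial reduction and acetal exchange are all that is asked.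

**9 from 8 from 4 and 5.** After removal of four methoxymethyl groups (9 to 8), both ring A–CH2 bonds are cut, giving 5,7-dihydroxycoumarin 4 and two molecules of 4-hydroxybenzyl alcohol 5. Benzylating phloroglucinol 1 itself was the neighbouring choice. It has three equivalent positions and would give statistical mixtures. In 4 only C6 and C8 are left, so exhaustive benzylation with two molecules of 5 has a single end point, reached through either mono-adduct 6 or 7.

**4 from 1 and 2.** The C4–C4a bond and the lactone O1–C2 bond are cut, giving phloroglucinol 1 and ethyl propiolate 2, joined through acrylate 3. The threefold symmetry of 1 removes any regiochemical question.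

**13 from 12.** The two B–OEt bonds are cut, giving boronic acid 12. The diethyl ester is needed because its alkoxides exchange with the chiral diol catalyst.

## Roads not taken

Alternative 1: ring A built last by Diels–Alder benzannulation.
- Cut: the C8–C8a and C4a–C5 bonds.
- Forward key step: the doubly benzylated 1-methoxy-1,3-bis(silyloxy)diene A2 adds across the C4a=C8a bond of enantiopure 5-bromo-dihydropyranone A1. Loss of the bromide and of the methoxy group then aromatises ring A to give A3, with free C5 and C7 hydroxyls.
- Merits: it is convergent. Both stereocentres are made on a small ring where asymmetric methods are strong. The benzyl groups arrive with fixed regiochemistry and no Friedel–Crafts step. No light- or acid-sensitive flavene and no osmium are involved. In these respects it is better than the chosen plan.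
- Weak points: A2 has a fully substituted ketene acetal terminus and a benzyl-bearing terminus, so both new bonds form at congested carbons. A1 is a vinylogous ester and therefore a poor dienophile. The aromatisation needs base or heat next to an epimerisable C3 centre in a ring prone to β-elimination of its C3 oxygen substituent. A1 and A2 each need a multi-step preparation.
- Comparison: the chosen plan is linear and less convergent, but every bond is made by a reaction known on the same substrate class, and the stereocentres are never exposed to base.

Alternative 2: carbene-catalysed dynamic crossed benzoin closing ring C.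
- Cut: the C3–C4 bond.
- Forward key step: a chiral triazolium-derived carbene and mild base convert racemic dialdehyde A4 into A5, which is identical with 18. The acyl-anion equivalent of the aromatic aldehyde adds to the α-aryloxy aldehyde while the latter racemises.
- Merits: one catalytic step closes ring C, sets C2 and C3 together, and gives the correct oxidation state at C4. There is no metal oxidant and no redox adjustment. In step and redox economy it beats the chosen plan.
- Weak points: the aromatic aldehyde of A4 sits between two ortho substituents on a very electron-rich ring, so the carbene is more likely to engage the aliphatic aldehyde, which would close the ring with the carbonyl at C3 and the carbinol at C4. Trans selectivity under dynamic resolution is not secured by any substrate element. A5 is itself labile to the base that the catalysis requires. A4 needs an O-alkylation of a hindered salicylaldehyde and the unmasking of a very sensitive aldehyde.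
- Comparison: the chosen plan sets C2 and C3 in two separate events, each with a close analogy, and fixes the trans relationship by anti addition to an existing centre.

Alternative 3: double boronate arylation of ring A ortho-quinone methides.
- Cut: the two CH2–aryl bonds.
- Forward key step: (2R,3R)-aromadendrin A6 is converted into bis-Mannich base A7. Heating A7 with boronic acid 12 expels the amine to give ortho-quinone methides at C6 and C8, which accept the aryl group from boron to give A8.
- Merits: both stereocentres are bought ready-made, the benzyl regiochemistry is dictated by the Mannich reaction, and the sequence is only a few steps. If A6 is accepted as a starting material, this is clearly the shortest road.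
- Weak points: thermal quinone methide generation needs heat and releases a secondary amine. Under these conditions a dihydroflavonol opens, epimerises and dehydrogenates. Two successive quinone methide captures must occur on one ring, in competition with dimerisation and amine re-addition. The Mannich step itself exposes the free α-ketol to base.
- Comparison: the chosen plan is independent of a scarce chiral natural product. It installs the benzyl groups on a robust achiral coumarin and exposes the stereocentres only to neutral or mildly acidic conditions.

Key step: step 8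

Remarks on the chemistry:
- Boronic acid 12 is treated as a purchasable building block; it is otherwise two routine steps from 4-bromophenol.
- The sense of induction of the tartaric acid monoamide in step 7 is assumed to carry over from simple chromene acetals. Both enantiomers of tartaric acid are available, so the catalyst antipode that gives (S)-15 is used.

## Route

Step 1
Reactants: 1 phloroglucinol; 2 ethyl propiolate
Product: 4 5,7-dihydroxycoumarin, via Z-aryl acrylate 3 (not isolated)
Conditions: ZnCl2 (1 equiv), neat, 90–100 °C
Reagents that add atoms: none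
Why: Pechmann-type coumarin synthesis: ZnCl2 activates the propiolate, the threefold-activated arene adds to its β-carbon to give Z-acrylate 3, and the ortho hydroxyl lactonises with loss of ethanol; all ring positions of 1 are equivalent, so only one product can form.

Step 2
Reactants: 4 5,7-dihydroxycoumarin; 5 4-hydroxybenzyl alcohol (two molecules are incorporated)
Product: 8 5,7-dihydroxy-6,8-bis(4-hydroxybenzyl)coumarin, via 8-monobenzyl coumarin 6 (not isolated), via 6-monobenzyl coumarin 7 (not isolated)
Conditions: 5 (3 equiv in all, added in portions), TsOH·H2O (10 mol %), 1,4-dioxane, 80 °C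
Reagents that add atoms: 4-hydroxybenzyl alcohol `OCc1ccc(O)cc1` (the second molecule of 5)
Why: Double Friedel–Crafts benzylation: acid converts each molecule of 5 into a 4-hydroxybenzyl cation (protonated para-quinone methide) that alkylates ring A at its only two activated CH positions, C8 and C6, with loss of one water per alkylation. Both mono-adducts 6 and 7 take up the second molecule of 5 and converge on 8, and no third activated position remains.

Step 3
Reactants: 8 5,7-dihydroxy-6,8-bis(4-hydroxybenzyl)coumarin
Product: 9 5,7-bis(methoxymethoxy)-6,8-bis[4-(methoxymethoxy)benzyl]coumarin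
Conditions: NaH (6 equiv), MOMCl (6 equiv), DMF, 0 °C to rt
Reagents that add atoms: chloromethyl methyl ether `COCCl` (four molecules are incorporated)
Why: Williamson-type O-alkylation of four phenoxides; NaH in DMF is chosen because the C5 and C7 hydroxyls are flanked by benzyl groups, and the lactone is inert to phenoxide.

Step 4
Reactants: 9 5,7-bis(methoxymethoxy)-6,8-bis[4-(methoxymethoxy)benzyl]coumarin
Product: 10 5,7-bis(methoxymethoxy)-6,8-bis[4-(methoxymethoxy)benzyl]-2H-chromen-2-ol (racemic lactol)
Conditions: i-Bu2AlH (1.2 equiv), CH2Cl2/toluene, −78 °C; aq. potassium sodium tartrate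
Reagents that add atoms: none
Why: Partial reduction of a lactone to a lactol; the tetrahedral aluminium hemiacetal persists at −78 °C until work-up, and aryl MOM ethers and diarylmethanes are untouched. The crude lactol is used directly.

Step 5
Reactants: 10 racemic lactol
Product: 11 2-ethoxy-5,7-bis(methoxymethoxy)-6,8-bis[4-(methoxymethoxy)benzyl]-2H-chromene (racemic)
Conditions: EtOH, PPTS (5 mol %), 3 Å MS, 0 °C to rt; Et3N quench
Reagents that add atoms: ethanol `CCO`
Why: Acid-catalysed acetalisation: the lactol ionises easily to the dialkoxy-stabilised benzopyrylium ion, which ethanol traps at C2; PPTS at this temperature is too weak to cleave aryl MOM ethers.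

Step 6
Reactants: 12 4-(methoxymethoxy)phenylboronic acid
Product: 13 diethyl 4-(methoxymethoxy)phenylboronate
Conditions: EtOH, 3 Å MS, reflux; evaporate, use crude
Reagents that add atoms: ethanol `CCO` (two molecules are incorporated)
Why: Reversible esterification of a boronic acid driven by removal of water; the diethyl ester can exchange its alkoxides for the chiral diol in step 7, which a pinacol ester could not.

Step 7
Reactants: 11 racemic 2-ethoxy-2H-chromene; 13 diethyl 4-(methoxymethoxy)phenylboronate
Product: 15 (2S)-5,7-bis(methoxymethoxy)-6,8-bis[4-(methoxymethoxy)benzyl]-2-[4-(methoxymethoxy)phenyl]-2H-chromene, via benzopyrylium cation 14 (not isolated)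
Conditions: 13 (2 equiv), tartaric acid N,N-dibenzyl monoamide (10 mol %, antipode leading to 2S), Ce(OTf)4 (8 mol %), EtOAc, −20 °C, dark
Reagents that add atoms: none
Why: Enantioselective boronate addition to a chromene acetal under combined chiral Brønsted acid and Lewis acid catalysis. Ce(OTf)4 (tetravalent cerium) and the dihydroxy acid ionise 11 to pyrylium 14, the diol unit of the catalyst exchanges onto boron, and the aryl group migrates from the chiral boronate to C2 within the ion pair, setting C2 (S). Attack at C4 is disfavoured by the peri 5-methoxymethoxy group.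

Step 8
Reactants: 15 (2S)-flav-3-ene
Product: 17 (2R,3S,4S)-5,7-bis(methoxymethoxy)-6,8-bis[4-(methoxymethoxy)benzyl]-2-[4-(methoxymethoxy)phenyl]chromane-3,4-diol, via cyclic osmate ester 16 (not isolated)
Conditions: OsO4 (3 mol %), NMO (1.5 equiv), acetone/H2O, 0 °C to rt, dark; aq. Na2SO3
Reagents that add atoms: OsO4 `O=[Os](=O)(=O)=O` (catalytic oxygen carrier); N-methylmorpholine N-oxide `C[N+]1([O-])CCOCC1`; water `O`
Why: OsO4 (octavalent osmium) adds to the C3=C4 bond in a concerted, suprafacial [3+2] cycloaddition to give cyclic osmate ester 16 (hexavalent osmium), which water hydrolyses to diol 17 while NMO returns osmium to the octavalent state (Upjohn dihydroxylation). The closest known reaction is the OsO4 dihydroxylation of flav-3-enes, which gives 2,3-trans-3,4-cis flavan-3,4-diols. No ring of the target is closed; the only ring formed is the transient five-membered osmate ester, closed by the [3+2] addition and opened again on hydrolysis. C3 and C4 are both set by the existing C2 stereocentre: the 4-(methoxymethoxy)phenyl group screens its own face of the nearly planar chromene, so osmium arrives anti to it and the C3 oxygen ends trans to the aryl group (3S here, 3R once C4 is a ketone), and the cis mode of addition fixes C4 (4S) relative to C3. The step needs facial selectivity and chemoselectivity: the first comes from the C2 substituent, the second from the fact that C3=C4 is the only non-aromatic π bond and is activated by the electron-rich ring A. Because C6 and C8 are blocked and all phenols are capped, the acid-labile benzylic diol cannot condense with another ring A, and neutral conditions in the dark keep the C2–O bond of 15 from ionising before it reacts.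

Step 9
Reactants: 17 (2R,3S,4S)-flavan-3,4-diol
Product: 18 (2R,3R)-3-hydroxy-5,7-bis(methoxymethoxy)-6,8-bis[4-(methoxymethoxy)benzyl]-2-[4-(methoxymethoxy)phenyl]chroman-4-one
Conditions: activated MnO2 (15 equiv), CH2Cl2, rt
Reagents that add atoms: none
Why: MnO2 (tetravalent manganese) oxidises benzylic alcohols, here one activated by ortho and para alkoxy groups, far faster than saturated secondary alcohols, so only the C4 hydroxyl is converted. The C4 stereocentre disappears and the 2,3-trans relationship set in step 8 remains.

Step 10
Reactants: 18 penta-O-methoxymethyl dihydroflavonol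
Product: 19 gericudranin D
Conditions: HCl (3 M in MeOH), MeOH/THF, 45 °C
Reagents that add atoms: none
Why: Acid-catalysed acetal methanolysis of five aryl MOM ethers, the CH2OMe units leaving as dimethoxymethane. Trans-dihydroflavonols tolerate methanolic HCl, any acid enolisation at C3 would return the more stable trans isomer, and the blocked C6 and C8 positions cannot be hydroxymethylated.

## Compound list

```
1 | phloroglucinol (benzene-1,3,5-triol) | Oc1cc(O)cc(O)c1 | starting material
2 | ethyl propiolate | C#CC(=O)OCC | starting material
3 | ethyl (Z)-3-(2,4,6-trihydroxyphenyl)acrylate | CCOC(=O)/C=C\c1c(O)cc(O)cc1O | intermediate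
4 | 5,7-dihydroxycoumarin (5,7-dihydroxy-2H-chromen-2-one) | O=C1C=Cc2c(O)cc(O)cc2O1 | intermediate
5 | 4-hydroxybenzyl alcohol | OCc1ccc(O)cc1 | starting material
6 | 5,7-dihydroxy-8-(4-hydroxybenzyl)coumarin | O=C1C=Cc2c(O)cc(O)c(Cc3ccc(O)cc3)c2O1 | intermediate
7 | 5,7-dihydroxy-6-(4-hydroxybenzyl)coumarin | O=C1C=Cc2c(O)c(Cc3ccc(O)cc3)c(O)cc2O1 | intermediate
8 | 5,7-dihydroxy-6,8-bis(4-hydroxybenzyl)coumarin | O=C1C=Cc2c(O)c(Cc3ccc(O)cc3)c(O)c(Cc3ccc(O)cc3)c2O1 | intermediate
9 | 5,7-bis(methoxymethoxy)-6,8-bis[4-(methoxymethoxy)benzyl]coumarin | O=C1C=Cc2c(OCOC)c(Cc3ccc(OCOC)cc3)c(OCOC)c(Cc3ccc(OCOC)cc3)c2O1 | intermediate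
10 | 5,7-bis(methoxymethoxy)-6,8-bis[4-(methoxymethoxy)benzyl]-2H-chromen-2-ol (racemic lactol) | OC1C=Cc2c(OCOC)c(Cc3ccc(OCOC)cc3)c(OCOC)c(Cc3ccc(OCOC)cc3)c2O1 | intermediate
11 | 2-ethoxy-5,7-bis(methoxymethoxy)-6,8-bis[4-(methoxymethoxy)benzyl]-2H-chromene (racemic) | CCOC1C=Cc2c(OCOC)c(Cc3ccc(OCOC)cc3)c(OCOC)c(Cc3ccc(OCOC)cc3)c2O1 | intermediate
12 | 4-(methoxymethoxy)phenylboronic acid | COCOc1ccc(B(O)O)cc1 | starting material
13 | diethyl 4-(methoxymethoxy)phenylboronate | CCOB(OCC)c1ccc(OCOC)cc1 | intermediate
14 | 5,7-bis(methoxymethoxy)-6,8-bis[4-(methoxymethoxy)benzyl]chromenylium (1-benzopyrylium) cation | c1cc2c(OCOC)c(Cc3ccc(OCOC)cc3)c(OCOC)c(Cc3ccc(OCOC)cc3)c2[o+]c1 | intermediate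
15 | (2S)-5,7-bis(methoxymethoxy)-6,8-bis[4-(methoxymethoxy)benzyl]-2-[4-(methoxymethoxy)phenyl]-2H-chromene (flav-3-ene) | C1=C[C@@H](c2ccc(OCOC)cc2)Oc2c(Cc3ccc(OCOC)cc3)c(OCOC)c(Cc3ccc(OCOC)cc3)c(OCOC)c12 | intermediate
16 | cyclic osmate ester of 17 (3,4-O-dioxo-osmium glycolate, hexavalent osmium, oxygens trans to the C2 aryl group) | O=[Os]1(=O)O[C@H]2c3c(OCOC)c(Cc4ccc(OCOC)cc4)c(OCOC)c(Cc4ccc(OCOC)cc4)c3O[C@H](c3ccc(OCOC)cc3)[C@H]2O1 | intermediate
17 | (2R,3S,4S)-5,7-bis(methoxymethoxy)-6,8-bis[4-(methoxymethoxy)benzyl]-2-[4-(methoxymethoxy)phenyl]chromane-3,4-diol (2,3-trans-3,4-cis) | O[C@H]1c2c(OCOC)c(Cc3ccc(OCOC)cc3)c(OCOC)c(Cc3ccc(OCOC)cc3)c2O[C@H](c2ccc(OCOC)cc2)[C@H]1O | intermediate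
18 | (2R,3R)-3-hydroxy-5,7-bis(methoxymethoxy)-6,8-bis[4-(methoxymethoxy)benzyl]-2-[4-(methoxymethoxy)phenyl]chroman-4-one | O=C1c2c(OCOC)c(Cc3ccc(OCOC)cc3)c(OCOC)c(Cc3ccc(OCOC)cc3)c2O[C@H](c2ccc(OCOC)cc2)[C@H]1O | intermediate
19 | gericudranin D, (2R,3R)-3,5,7-trihydroxy-6,8-bis(4-hydroxybenzyl)-2-(4-hydroxyphenyl)chroman-4-one | O=C1c2c(O)c(Cc3ccc(O)cc3)c(O)c(Cc3ccc(O)cc3)c2O[C@H](c2ccc(O)cc2)[C@H]1O | target
```

## Step count and risks

Total: 10 steps. Longest linear sequence: 9 steps (steps 1–5, then 7–10); step 6 is a one-step branch.

**Step 8 (key step).**
- What may go wrong: incomplete facial discrimination, because the directing aryl group is two atoms away from C4 and the peri 5-methoxymethoxy group can tilt the ring. The osmium/N-oxide system may also over-oxidise the very electron-rich benzylic diol. The C2–O bond of the flavene may ionise or open under light before the alkene reacts.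
- Fallback: set out from 15 with a reagent-controlled epoxidation whose catalyst antipode is matched to anti attack. Jacobsen's salen complex C36H52ClMnN2O2 (trivalent manganese) with NaOCl and 4-phenylpyridine N-oxide in CH2Cl2 at 0 °C should give the 3,4-epoxide trans to the C2 aryl group F1. This labile benzylic epoxide is opened at C4 by water (wet acetone, trace PPTS) to the 2,3-trans-3,4-trans diol F2; any C4 epimer formed is 17 itself. MnO2 as in step 9 converts F2 into 18, where the route is rejoined. Catalyst and substrate then favour the same face, and no osmium is present.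

**Step 7.**
- What may go wrong: erosion of enantioselectivity, either by uncatalysed aryl transfer to the strongly stabilised pyrylium ion or by re-ionisation of the C2–O bond of the product under the Lewis acid. Partial loss of MOM groups and competing attack at C4 are lesser concerns.
- Fallback: set out from 11 and boronic acid 12. Coupling with Ni(cod)2 (zerovalent nickel) and PPh3 in dioxane/tert-amyl alcohol should give the racemic flavene F3. Preparative chromatography on a cellulose carbamate chiral phase, with neutral eluent and in the dark, separates 15 from its (2R) antipode F4. The route is rejoined at 15.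

**Step 2.**
- What may go wrong: self-condensation of 5 through its quinone methide may outrun the second alkylation of the lactone-deactivated ring, and the new phenol rings may be alkylated further.
- Fallback: reverse the order and benzylate the stronger nucleophile. Set out from 1 and 5 in hot water without acid. Through 2-(4-hydroxybenzyl)phloroglucinol F5 this gives 2,4-bis(4-hydroxybenzyl)phloroglucinol F6, which has to be separated from mono- and tribenzyl congeners. Treating F6 with 2 and ZnCl2 as in step 1 closes the lactone at the single remaining CH, through Z-acrylate F7. The route is rejoined at 8.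

**Step 9.**
- What may go wrong: oxidative C3–C4 cleavage of the cis-diol on the MnO2 surface, or further dehydrogenation of the ketol to the flavonol.
- Fallback: set out from 17. TBSCl and imidazole in DMF are expected to silylate the equatorial C3 hydroxyl in preference to the pseudo-axial C4 hydroxyl, which is screened by the peri substituent, giving 3-O-silyl diol F8. Dess–Martin periodinane with NaHCO3 in CH2Cl2 then oxidises the only free alcohol to 3-O-silyl ketone F9, with no glycol left to cleave. The methanolic HCl of step 10 removes the silyl group together with the MOM ethers. The route is rejoined at 19.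

## Further compounds

```
F1 | step 8 | (2R)-3,4-epoxy-5,7-bis(methoxymethoxy)-6,8-bis[4-(methoxymethoxy)benzyl]-2-[4-(methoxymethoxy)phenyl]chromane, epoxide oxygen trans to the C2 aryl group | O1[C@H]2c3c(OCOC)c(Cc4ccc(OCOC)cc4)c(OCOC)c(Cc4ccc(OCOC)cc4)c3O[C@H](c3ccc(OCOC)cc3)[C@@H]12
F2 | step 8 | (2R,3S,4R)-5,7-bis(methoxymethoxy)-6,8-bis[4-(methoxymethoxy)benzyl]-2-[4-(methoxymethoxy)phenyl]chromane-3,4-diol (2,3-trans-3,4-trans) | O[C@@H]1c2c(OCOC)c(Cc3ccc(OCOC)cc3)c(OCOC)c(Cc3ccc(OCOC)cc3)c2O[C@H](c2ccc(OCOC)cc2)[C@H]1O
F3 | step 7 | racemic 5,7-bis(methoxymethoxy)-6,8-bis[4-(methoxymethoxy)benzyl]-2-[4-(methoxymethoxy)phenyl]-2H-chromene | C1=CC(c2ccc(OCOC)cc2)Oc2c(Cc3ccc(OCOC)cc3)c(OCOC)c(Cc3ccc(OCOC)cc3)c(OCOC)c12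
F4 | step 7 | (2R)-5,7-bis(methoxymethoxy)-6,8-bis[4-(methoxymethoxy)benzyl]-2-[4-(methoxymethoxy)phenyl]-2H-chromene | C1=C[C@H](c2ccc(OCOC)cc2)Oc2c(Cc3ccc(OCOC)cc3)c(OCOC)c(Cc3ccc(OCOC)cc3)c(OCOC)c12
F5 | step 2 | 2-(4-hydroxybenzyl)benzene-1,3,5-triol | Oc1cc(O)c(Cc2ccc(O)cc2)c(O)c1
F6 | step 2 | 2,4-bis(4-hydroxybenzyl)benzene-1,3,5-triol | Oc1cc(O)c(Cc2ccc(O)cc2)c(O)c1Cc1ccc(O)cc1
F7 | step 2 | ethyl (Z)-3-[2,4,6-trihydroxy-3,5-bis(4-hydroxybenzyl)phenyl]acrylate | CCOC(=O)/C=C\c1c(O)c(Cc2ccc(O)cc2)c(O)c(Cc2ccc(O)cc2)c1O
F8 | step 9 | (2R,3S,4S)-3-(tert-butyldimethylsilyloxy)-5,7-bis(methoxymethoxy)-6,8-bis[4-(methoxymethoxy)benzyl]-2-[4-(methoxymethoxy)phenyl]chroman-4-ol | O[C@H]1c2c(OCOC)c(Cc3ccc(OCOC)cc3)c(OCOC)c(Cc3ccc(OCOC)cc3)c2O[C@H](c2ccc(OCOC)cc2)[C@H]1O[Si](C)(C)C(C)(C)C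
F9 | step 9 | (2R,3R)-3-(tert-butyldimethylsilyloxy)-5,7-bis(methoxymethoxy)-6,8-bis[4-(methoxymethoxy)benzyl]-2-[4-(methoxymethoxy)phenyl]chroman-4-one | O=C1c2c(OCOC)c(Cc3ccc(OCOC)cc3)c(OCOC)c(Cc3ccc(OCOC)cc3)c2O[C@H](c2ccc(OCOC)cc2)[C@H]1O[Si](C)(C)C(C)(C)C
A1 | alternative 1 | (2R,3R)-5-bromo-3-(tert-butyldimethylsilyloxy)-2-[4-(methoxymethoxy)phenyl]-2,3-dihydro-4H-pyran-4-one | O=C1C(Br)=CO[C@H](c2ccc(OCOC)cc2)[C@H]1O[Si](C)(C)C(C)(C)C
A2 | alternative 1 | 1-methoxy-1,3-bis(trimethylsilyloxy)buta-1,3-diene carrying 4-(methoxymethoxy)benzyl groups at C2 and C4 | COC(O[Si](C)(C)C)=C(Cc1ccc(OCOC)cc1)C(O[Si](C)(C)C)=CCc1ccc(OCOC)cc1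
A3 | alternative 1 | (2R,3R)-3-(tert-butyldimethylsilyloxy)-5,7-dihydroxy-6,8-bis[4-(methoxymethoxy)benzyl]-2-[4-(methoxymethoxy)phenyl]chroman-4-one | O=C1c2c(O)c(Cc3ccc(OCOC)cc3)c(O)c(Cc3ccc(OCOC)cc3)c2O[C@H](c2ccc(OCOC)cc2)[C@H]1O[Si](C)(C)C(C)(C)C
A4 | alternative 2 | racemic 2-{2-formyl-3,5-bis(methoxymethoxy)-4,6-bis[4-(methoxymethoxy)benzyl]phenoxy}-2-[4-(methoxymethoxy)phenyl]acetaldehyde | O=CC(Oc1c(C=O)c(OCOC)c(Cc2ccc(OCOC)cc2)c(OCOC)c1Cc1ccc(OCOC)cc1)c1ccc(OCOC)cc1
A5 | alternative 2 | (2R,3R)-3-hydroxy-5,7-bis(methoxymethoxy)-6,8-bis[4-(methoxymethoxy)benzyl]-2-[4-(methoxymethoxy)phenyl]chroman-4-one (identical with 18) | O=C1c2c(OCOC)c(Cc3ccc(OCOC)cc3)c(OCOC)c(Cc3ccc(OCOC)cc3)c2O[C@H](c2ccc(OCOC)cc2)[C@H]1O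
A6 | alternative 3 | (2R,3R)-aromadendrin, (2R,3R)-3,5,7-trihydroxy-2-(4-hydroxyphenyl)chroman-4-one | O=C1c2c(O)cc(O)cc2O[C@H](c2ccc(O)cc2)[C@H]1O
A7 | alternative 3 | (2R,3R)-6,8-bis[(dimethylamino)methyl]-3,5,7-trihydroxy-2-[4-(methoxymethoxy)phenyl]chroman-4-one | O=C1c2c(O)c(CN(C)C)c(O)c(CN(C)C)c2O[C@H](c2ccc(OCOC)cc2)[C@H]1O
A8 | alternative 3 | (2R,3R)-3,5,7-trihydroxy-6,8-bis[4-(methoxymethoxy)benzyl]-2-[4-(methoxymethoxy)phenyl]chroman-4-one | O=C1c2c(O)c(Cc3ccc(OCOC)cc3)c(O)c(Cc3ccc(OCOC)cc3)c2O[C@H](c2ccc(OCOC)cc2)[C@H]1O
```
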